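**Target:** (6R)-6-[(1E,4S,6R,8R,9E)-4,6,8-trihydroxy-10-phenyldeca-1,9-dien-1-yl]-5,6-dihydro-2H-pyran-2-one. C4′/C6′ are anti and C6′/C8′ are syn.

**Retrosynthetic overview**
1. The dihydropyranone ring is formed last: tandem ring-closing/cross metathesis joins triol 10 (C2′–C10′) and acrylate 15 (C2–C6, C1′) and creates the C1′=C2′ E-alkene.
2. Triol 10 comes from aldehyde 8 by reagent-controlled allylboration (C4′); the oxidative work-up also removes the boron tether.
3. Key disconnection: the C6′–O bond, made by a boron-tethered oxa-Michael addition on δ-hydroxy enal 6, which relays C8′ to C6′ (syn).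
4. Enal 6 comes from cinnamaldehyde (allylboration sets C8′, then cross-metathesis with crotonaldehyde); acrylate 15 comes from acrolein (allylboration sets C6, then O-acylation).
5. Ring order: temporary 1,3,2-dioxaborinane (step 3, removed in step 4), then the dihydropyranone (step 7).

Assumption: chiral boranes, catalysts and phenylboronic acid are treated as reagents without compound numbers; ring carbons are C2–C6 and side-chain carbons C1′–C10′ counted from the lactone.

**Step 1**
Reactants: 1 cinnamaldehyde; 2 allylmagnesium bromide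
Product: 4 (1E,3R)-1-phenylhexa-1,5-dien-3-ol, via O-borinate 3 (not isolated)
Conditions: (+)-Ipc2BOMe [(−)-α-pinene series], 2, Et2O, −78 °C → rt; then 1, −78 °C; 3 M NaOH, 30% H2O2, rt
Reagents that add atoms: none
Why: Brown asymmetric allylboration, in which the allylborane of the (−)-α-pinene series delivers allyl to the Re face of the aldehyde through a chair six-membered transition state and so sets C8′ as R, the borinate being cleaved by alkaline peroxide.

**Step 2**
Reactants: 4 (1E,3R)-1-phenylhexa-1,5-dien-3-ol; 5 (E)-but-2-enal (crotonaldehyde)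
Product: 6 (2E,5R,6E)-5-hydroxy-7-phenylhepta-2,6-dienal
Conditions: 5 (5 equiv), second-generation Hoveyda–Grubbs catalyst RuCl2(H2IMes)(=CH-C6H4-2-OiPr) (3 mol%), CH2Cl2, 40 °C
Reagents that add atoms: none
Why: Olefin cross-metathesis of the terminal alkene with excess crotonaldehyde is E-selective and leaves the hindered 1,2-disubstituted styrenyl alkene and the free carbinol (C8′) untouched.

**Step 3**
Reactants: 6 (2E,5R,6E)-5-hydroxy-7-phenylhepta-2,6-dienal
Product: 8 2-[(4S,6R)-2-phenyl-6-[(E)-2-phenylethenyl]-1,3,2-dioxaborinan-4-yl]acetaldehyde, via boronic hemiester 7 (not isolated)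
Conditions: PhB(OH)2 (1.2 equiv), (R)-α,α-diphenylprolinol trimethylsilyl ether (20 mol%), PhCO2H (20 mol%), toluene, 0 °C → rt
Reagents that add atoms: phenylboronic acid, OB(O)c1ccccc1
Why: Proposed new method: a boron-tethered intramolecular oxa-Michael addition to an enal under secondary-amine (iminium) catalysis, in which 6 and PhB(OH)2 condense reversibly to hemiester 7, the amine turns the enal into an iminium ion, and the B–OH oxygen (made nucleophilic by benzoate binding at boron) adds 6-exo to C6′ through a chair transition state with the styryl group and the iminium arm pseudo-equatorial, so the new C6′–O bond forms syn to C8′ (C6′ R in the target; the R-configured catalyst exposes the same Si face, a matched case, and the cis-4,6-dioxaborinane is also the thermodynamic product of the reversible addition); the closest known reactions are the tertiary-amine/thiourea-catalysed boronic acid oxa-Michael addition to γ- and δ-hydroxy enones and the base-mediated hemiacetal oxa-Michael addition to δ-hydroxy enoates, neither shown for enals under iminium activation or for relay from a secondary allylic carbinol.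

**Step 4**
Reactants: 8 2-[(4S,6R)-2-phenyl-6-[(E)-2-phenylethenyl]-1,3,2-dioxaborinan-4-yl]acetaldehyde; 2 allylmagnesium bromide
Product: 10 (1E,3R,5R,7S)-1-phenyldeca-1,9-diene-3,5,7-triol, via borinate-boronate adduct 9 (not isolated)
Conditions: (−)-Ipc2BOMe [(+)-α-pinene series], 2, Et2O, −78 °C → rt; then 8, −78 °C; 3 M NaOH, 30% H2O2, 0 °C → rt
Reagents that add atoms: none
Why: Brown allylboration under reagent control, in which the allylborane of the (+)-α-pinene series attacks the Si face of the aldehyde and sets C4′ as S (anti to C6′), while the alkaline peroxide work-up cleaves the borinate and oxidises the B–Ph bond so that the boron tether leaves as phenol and borate without a separate deprotection.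

**Step 5**
Reactants: 11 acrolein; 2 allylmagnesium bromide
Product: 13 (3R)-hexa-1,5-dien-3-ol, via O-borinate 12 (not isolated)
Conditions: (+)-Ipc2BOMe [(−)-α-pinene series], 2, Et2O, −78 °C → rt; then 11, −78 °C; 3 M NaOH, 30% H2O2; distillation
Reagents that add atoms: none
Why: Brown asymmetric allylboration with Re-face delivery of allyl to acrolein (1,2-addition) sets the future lactone carbon C6 as R.

**Step 6**
Reactants: 13 (3R)-hexa-1,5-dien-3-ol; 14 acryloyl chloride
Product: 15 (3R)-hexa-1,5-dien-3-yl prop-2-enoate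
Conditions: Et3N, DMAP (cat.), CH2Cl2, 0 °C
Reagents that add atoms: none
Why: DMAP-catalysed O-acylation forms the ester C–O bond that becomes the lactone C–O bond and does not touch the carbinol stereocentre.

**Step 7**
Reactants: 10 (1E,3R,5R,7S)-1-phenyldeca-1,9-diene-3,5,7-triol; 15 (3R)-hexa-1,5-dien-3-yl prop-2-enoate
Product: 17 (6R)-6-[(1E,4S,6R,8R,9E)-4,6,8-trihydroxy-10-phenyldeca-1,9-dien-1-yl]-5,6-dihydro-2H-pyran-2-one, via vinyl lactone 16 (not isolated)
Conditions: 15 (3 equiv), second-generation Hoveyda–Grubbs catalyst RuCl2(H2IMes)(=CH-C6H4-2-OiPr) (10 mol%), 2,6-dichloro-1,4-benzoquinone (10 mol%), CH2Cl2, 40 °C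
Reagents that add atoms: none
Why: Tandem ring-closing/cross metathesis, in which the acrylate closes onto the homoallylic vinyl group to give the six-membered vinyl lactone 16 and its remaining vinyl group then undergoes E-selective cross-metathesis with the terminal alkene of 10, with no stereocentre involved.

**Compound list**
1 | cinnamaldehyde | O=C/C=C/c1ccccc1 | starting material
2 | allylmagnesium bromide | C=CC[Mg]Br | starting material
3 | O-diisopinocampheylborinate of 4 [(−)-α-pinene series] | C=CC[C@@H](OB([C@H]1C[C@H]2C[C@H](C2(C)C)[C@@H]1C)[C@H]1C[C@H]2C[C@H](C2(C)C)[C@@H]1C)/C=C/c1ccccc1 | intermediate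
4 | (1E,3R)-1-phenylhexa-1,5-dien-3-ol | C=CC[C@@H](O)/C=C/c1ccccc1 | intermediate
5 | (E)-but-2-enal (crotonaldehyde) | C/C=C/C=O | starting material
6 | (2E,5R,6E)-5-hydroxy-7-phenylhepta-2,6-dienal | O=C/C=C/C[C@@H](O)/C=C/c1ccccc1 | intermediate
7 | (1E,3R,5E)-7-oxo-1-phenylhepta-1,5-dien-3-yl hydrogen phenylboronate (boronic hemiester of 6) | O=C/C=C/C[C@@H](OB(O)c1ccccc1)/C=C/c1ccccc1 | intermediate
8 | 2-[(4S,6R)-2-phenyl-6-[(E)-2-phenylethenyl]-1,3,2-dioxaborinan-4-yl]acetaldehyde (cis-4,6) | O=CC[C@@H]1C[C@H](/C=C/c2ccccc2)OB(c2ccccc2)O1 | intermediate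
9 | O-diisopinocampheylborinate [(+)-α-pinene series] of the (S)-allyl adduct of 8, cyclic phenylboronate intact | C=CC[C@H](OB([C@@H]1C[C@@H]2C[C@@H](C2(C)C)[C@H]1C)[C@@H]1C[C@@H]2C[C@@H](C2(C)C)[C@H]1C)C[C@@H]1C[C@H](/C=C/c2ccccc2)OB(c2ccccc2)O1 | intermediate
10 | (1E,3R,5R,7S)-1-phenyldeca-1,9-diene-3,5,7-triol | C=CC[C@H](O)C[C@@H](O)C[C@@H](O)/C=C/c1ccccc1 | intermediate
11 | acrolein | C=CC=O | starting material
12 | O-diisopinocampheylborinate of 13 [(−)-α-pinene series] | C=CC[C@H](C=C)OB([C@H]1C[C@H]2C[C@H](C2(C)C)[C@@H]1C)[C@H]1C[C@H]2C[C@H](C2(C)C)[C@@H]1C | intermediate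
13 | (3R)-hexa-1,5-dien-3-ol | C=CC[C@H](C=C)O | intermediate
14 | acryloyl chloride | C=CC(=O)Cl | starting material
15 | (3R)-hexa-1,5-dien-3-yl prop-2-enoate | C=CC[C@H](C=C)OC(=O)C=C | intermediate
16 | (6R)-6-ethenyl-5,6-dihydro-2H-pyran-2-one | O=C1C=CC[C@H](C=C)O1 | intermediate
17 | (6R)-6-[(1E,4S,6R,8R,9E)-4,6,8-trihydroxy-10-phenyldeca-1,9-dien-1-yl]-5,6-dihydro-2H-pyran-2-one | O=C1C=CC[C@H](/C=C/C[C@H](O)C[C@@H](O)C[C@@H](O)/C=C/c2ccccc2)O1 | target

**Step count and risks**
Total steps: 7. Longest linear sequence: 5 (steps 1, 2, 3, 4, 7).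

Most likely to fail, step 3 (the proposed new step). The amine may instead form a dienamine from 6 and dehydrate it to the conjugated trienal, or the dioxaborinane may form with low syn selectivity. The fallback uses known chemistry, sets out from 6 and comes back at 10. The Bi(NO3)3·5H2O-mediated two-component hemiacetal/oxa-conjugate addition with acetaldehyde (CH2Cl2, rt) gives the all-cis ethylidene acetal 2-[(2R,4S,6R)-2-methyl-6-[(E)-2-phenylethenyl]-1,3-dioxan-4-yl]acetaldehyde F1. Brown allylboration as in step 4 passes through the O-diisopinocampheylborinate of the allyl adduct F2 and gives (2S)-1-[(2R,4R,6R)-2-methyl-6-[(E)-2-phenylethenyl]-1,3-dioxan-4-yl]pent-4-en-2-ol F3. Transacetalisation with CSA in MeOH at rt then releases triol 10. This costs one extra step.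

Second, step 7. The free triol may slow the ruthenium catalyst, or the allylic styrenyl carbinol may isomerise or be cleaved. The fallback is a protected, two-stage coupling that sets out from 10 and 15 and comes back at 17. Triol 10 is silylated (TESOTf, 2,6-lutidine, CH2Cl2, −78 °C) to the tris(triethylsilyl) ether of 10 F4. Acrylate 15 is cyclised alone (second-generation Grubbs catalyst RuCl2(H2IMes)(PCy3)(=CHPh), CH2Cl2, 40 °C) and vinyl lactone 16 is isolated. Cross-metathesis of F4 with 16 (second-generation Hoveyda–Grubbs catalyst, CH2Cl2, 40 °C) gives the tris(triethylsilyl) ether of 17 F5. HF·pyridine in THF at 0 °C then gives 17.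

Third, step 2. The δ-hydroxy enal 6 is prone to dehydration, and crotonaldehyde cross-metathesis can stall. The fallback sets out from 4 and comes back at 6. Cross-metathesis of 4 with methyl acrylate (second-generation Grubbs catalyst, CH2Cl2, 40 °C) gives methyl (2E,5R,6E)-5-hydroxy-7-phenylhepta-2,6-dienoate F6. Reduction with iBu2AlH (CH2Cl2, −78 °C) gives (2E,5R,6E)-7-phenylhepta-2,6-diene-1,5-diol F7. Selective oxidation of the primary allylic alcohol with TEMPO/PhI(OAc)2 (CH2Cl2, rt) then gives 6.

**Further compounds**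
F1 | step 3 | 2-[(2R,4S,6R)-2-methyl-6-[(E)-2-phenylethenyl]-1,3-dioxan-4-yl]acetaldehyde | O=CC[C@@H]1C[C@H](/C=C/c2ccccc2)O[C@H](C)O1
F2 | step 3 | O-diisopinocampheylborinate [(+)-α-pinene series] of F3 | C=CC[C@H](OB([C@@H]1C[C@@H]2C[C@@H](C2(C)C)[C@H]1C)[C@@H]1C[C@@H]2C[C@@H](C2(C)C)[C@H]1C)C[C@@H]1C[C@H](/C=C/c2ccccc2)O[C@H](C)O1
F3 | step 3 | (2S)-1-[(2R,4R,6R)-2-methyl-6-[(E)-2-phenylethenyl]-1,3-dioxan-4-yl]pent-4-en-2-ol | C=CC[C@H](O)C[C@@H]1C[C@H](/C=C/c2ccccc2)O[C@H](C)O1
F4 | step 7 | tris(triethylsilyl) ether of 10 | C=CC[C@H](O[Si](CC)(CC)CC)C[C@@H](O[Si](CC)(CC)CC)C[C@@H](O[Si](CC)(CC)CC)/C=C/c1ccccc1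
F5 | step 7 | tris(triethylsilyl) ether of 17 | O=C1C=CC[C@H](/C=C/C[C@H](O[Si](CC)(CC)CC)C[C@@H](O[Si](CC)(CC)CC)C[C@@H](O[Si](CC)(CC)CC)/C=C/c2ccccc2)O1
F6 | step 2 | methyl (2E,5R,6E)-5-hydroxy-7-phenylhepta-2,6-dienoate | COC(=O)/C=C/C[C@@H](O)/C=C/c1ccccc1
F7 | step 2 | (2E,5R,6E)-7-phenylhepta-2,6-diene-1,5-diol | OC/C=C/C[C@@H](O)/C=C/c1ccccc1
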